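The seven-membered ring C4–C5–C6–C7–C8–C9–C10 is grown from the cyclohexanone ring of an enantioenriched cis-fused Wieland–Miescher-type decalin by inserting C8 (target numbering: C1 ketone, C2=C3, cyclobutane C4/C5/C10/C11, gem-dimethyl C6, oxygenated C7 and C9). Because C10 is quaternary, the C9 ketone enolises only towards C7; FeCl3 cleavage of the C7–C9 bond of the derived siloxycyclopropane gives the cycloheptenone in one operation. That enone, flanked by quaternary C10 and C6, cannot enolise, so it survives the enolate alkylation (C11 to C5) that closes the cyclobutane, and it then accepts the C7 oxygen. The precursor is a bicyclo[4.1.0] siloxycyclopropane fused to a methylcyclohexene.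

Key step: step 11

Remark: 2,5,5-trimethylcyclohexane-1,3-dione is taken as a purchasable dione (otherwise one C-methylation from dimedone).

Step 1
Reactants: 1 2,5,5-trimethylcyclohexane-1,3-dione; 2 pent-1-en-3-one
Product: 3 triketone 2,5,5-trimethyl-2-(3-oxopentyl)cyclohexane-1,3-dione
Conditions: Et3N (cat.), EtOAc, rt
Reagents that add atoms: none
Why: Michael addition of the 1,3-dione to the vinyl ketone (first half of a Robinson annulation) joins C10 to C11; C10 is still prochiral.

Step 2
Reactants: 3 triketone
Product: 4 (8aS)-3,3,5,8a-tetramethyl-3,4,8,8a-tetrahydronaphthalene-1,6(2H,7H)-dione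
Conditions: L-phenylalanine, (+)-camphorsulfonic acid, DMF, 30 → 70 °C
Reagents that add atoms: none
Why: Hajos–Parrish–Eder–Sauer–Wiechert aldol condensation (second half of the Robinson annulation): the L-amino acid enamine of the side-chain ketone attacks one of the two enantiotopic ring carbonyls, which should set C10 in the (S)-Wieland–Miescher sense.

Step 3
Reactants: 4 enedione
Product: 5 C9 ethylene ketal of 4
Conditions: HOCH2CH2OH, p-TsOH (cat.), 4 Å MS, rt
Reagents that add atoms: ethylene glycol, OCCO
Why: Acid-catalysed ketalisation should take the saturated C9 carbonyl in preference to the conjugated C2 carbonyl, as is usual for Wieland–Miescher-type enediones.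

Step 4
Reactants: 5 ketal enone
Product: 6 C2 ethyl dienol ether (C2=C3 and C4=C5)
Conditions: HC(OEt)3, p-TsOH (cat.), EtOH–dioxane, rt
Reagents that add atoms: triethyl orthoformate, CCOC(OCC)OCC
Why: Acid-catalysed dienol ether formation from the enone (the 3-alkoxy-3,5-diene chemistry of steroidal enones) moves the unsaturation to C4=C5 and makes C5 nucleophilic.

Step 5
Reactants: 6 dienol ether
Product: 7 C5-hydroxy enone ketal (C5-OH cis to the C10 methyl)
Conditions: mCPBA, THF–H2O, 0 °C
Reagents that add atoms: mCPBA, OOC(=O)c1cccc(Cl)c1; water, O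
Why: Vinylogous Rubottom-type γ-oxidation: the peracid should attack the diene terminus C5 axially on the face of the angular methyl (as in 6β-hydroxylation of steroidal dienol ethers), and hydrolysis returns the C2 enone.

Step 6
Reactants: 7 hydroxy enone ketal
Product: 8 C2 tosylhydrazone of 7
Conditions: TsNHNH2, EtOH, rt
Reagents that add atoms: p-toluenesulfonyl hydrazide, Cc1ccc(cc1)S(=O)(=O)NN
Why: Condensation of the only free carbonyl (C2) gives the α,β-unsaturated tosylhydrazone.

Step 7
Reactants: 8 tosylhydrazone
Product: 10 cis-fused alkene ketal (C2=C3; C4-H and C5-OH cis to the C10 methyl), via allylic diazene 9 (not isolated)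
Conditions: catecholborane, CHCl3, 0 °C; then NaOAc·3H2O, reflux
Reagents that add atoms: none
Why: Reductive alkene transposition of an enone tosylhydrazone: hydride should add to C2 opposite the angular methyl, and the suprafacial retro-ene loss of N2 from the allylic diazene then delivers hydrogen to C4 on the methyl face, giving the cis ring fusion as with steroidal 4-en-3-ones.

Step 8
Reactants: 10 alkene ketal
Product: 11 cis-fused hydroxy ketone (C9 ketone, C2=C3, C5-OH)
Conditions: 1 M HCl, THF, rt
Reagents that add atoms: water, O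
Why: Acetal hydrolysis frees the C9 ketone without touching the trisubstituted alkene or the stereocentres.

Step 9
Reactants: 11 hydroxy ketone
Product: 12 bis(trimethylsilyl) compound (C7=C9 silyl enol ether, C5 silyl ether)
Conditions: Me3SiOTf, Et3N, CH2Cl2, 0 °C
Reagents that add atoms: trimethylsilyl triflate, C[Si](C)(C)OS(=O)(=O)C(F)(F)F
Why: Soft enolisation–silylation can form only one enol ether because C10 is quaternary; the C5 hydroxyl is silylated at the same time.

Step 10
Reactants: 12 silyl enol ether
Product: 13 siloxycyclopropane (C8 bridging C7 and C9)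
Conditions: Et2Zn, CH2I2, CH2Cl2, 0 °C → rt
Reagents that add atoms: diiodomethane, ICI
Why: Furukawa-modified Simmons–Smith cyclopropanation should take the electron-rich silyl enol ether well ahead of the trisubstituted C2=C3 alkene; the cyclopropane face is of no consequence.

Step 11
Reactants: 13 siloxycyclopropane
Product: 15 hydroxy cycloheptenone (C9 ketone, C7=C8, C5-OH), via chloro ketone 14 (not isolated)
Conditions: FeCl3, DMF, 0 °C → rt; then NaOAc, MeOH, reflux
Reagents that add atoms: none
Why: FeCl3 oxidises the siloxycyclopropane by single-electron transfer to an oxygen-centred radical, which undergoes β-scission of the internal C7–C9 bond to the seven-membered C9 ketone with a C7 radical; this takes chlorine to give the β-chloro ketone, and NaOAc eliminates HCl to the enone. The closest known reaction type is the Saegusa–Ito one-carbon ring enlargement of cyclic silyl enol ethers through 1-siloxybicyclo[n.1.0]alkanes. No ring is closed: the six-membered ring C4–C5–C6–C7–C9–C10 becomes the seven-membered ring C4–C5–C6–C7–C8–C9–C10 by cleavage of the zero bridge. No stereocentre is created (C7 and C8 become sp2) and C4, C5 and C10 are untouched. The selectivity needed is internal over external cyclopropane bond cleavage, which strain relief and the secondary C7 radical should secure as is general for these substrates; the site of insertion is already fixed because quaternary C10 allowed the enol ether only towards C7.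

Step 12
Reactants: 15 hydroxy cycloheptenone
Product: 16 C5 mesylate of 15
Conditions: MsCl, Et3N, CH2Cl2, 0 °C
Reagents that add atoms: methanesulfonyl chloride, CS(=O)(=O)Cl
Why: Sulfonylation through the sulfene works on hindered secondary alcohols and leaves the C5–O bond, and so the C5 configuration, intact.

Step 13
Reactants: 16 mesylate
Product: 17 dienone mesylate (C1 ketone conjugated with C2=C3)
Conditions: t-BuOOH, Rh2(C6H10NO)4 (dirhodium tetracaprolactamate, 1 mol %), K2CO3, CH2Cl2, rt
Reagents that add atoms: tert-butyl hydroperoxide, CC(C)(C)OO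
Why: Dirhodium-catalysed allylic oxidation with tert-butylperoxy radicals should convert the ring methylene C1 next to the CH end of the C2=C3 alkene into the ketone (the regiochemistry of Δ5-steroid to 7-ketone oxidations); the cycloheptenone has no allylic hydrogen.

Step 14
Reactants: 17 dienone mesylate
Product: 18 tricyclic dienone, longipina-2,7-diene-1,9-dione
Conditions: KN(SiMe3)2, THF, −78 °C → rt
Reagents that add atoms: none
Why: Intramolecular enolate alkylation (4-exo-tet SN2): the kinetic cross-conjugated enolate at C11 sits on the ring face opposite the C5 mesylate of the cis-fused bicycle, so displacement with inversion at C5 should set C5 and C11 together, while the cycloheptenone cannot enolise.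

Step 15
Reactants: 18 tricyclic dienone
Product: 20 ketol, 7-hydroxylongipin-2-ene-1,9-dione (C7-OH on the C4 side), via boronate 19 (not isolated)
Conditions: B2pin2, CuCl (5 mol %), NaOtBu, (R,S)-Josiphos, MeOH, THF, rt; then NaBO3·4H2O, H2O
Reagents that add atoms: sodium perborate, [Na+].[Na+].O[B-]1(O)OO[B-](O)(O)OO1
Why: Copper-catalysed conjugate borylation should take the C7=C8 enone ahead of the β,β-disubstituted bridged enone, and perborate oxidises the C–B bond with retention; the substrate has little facial bias at C7, so the ligand enantiomer is the one that delivers boron to the C4-side face.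

Step 16
Reactants: 20 ketol
Product: 21 diol, 7,9-dihydroxylongipin-2-en-1-one (C9-OH on the C11 side, trans to C7-OH)
Conditions: Me4NBH(OAc)3, MeCN–AcOH, −30 °C
Reagents that add atoms: none
Why: Evans–Saksena reduction: the C7 hydroxyl binds boron and delivers hydride intramolecularly to C9, which should give the 1,3-anti diol and leave the unactivated bridged enone alone.

Step 17
Reactants: 21 diol
Product: 22 9-acetate of 21
Conditions: Ac2O (1.1 equiv), pyridine, 0 °C
Reagents that add atoms: acetic anhydride, CC(=O)OC(C)=O
Why: Sterically controlled acylation: the C9 hydroxyl, next to C10 whose substituents are tied back in the cyclobutane, should react before the neopentyl C7 hydroxyl next to the gem-dimethyl carbon.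

Step 18
Reactants: 22 9-acetate; 23 angelic acid
Product: 24 target, 9-acetoxy-7-angeloyloxylongipin-2-en-1-one
Conditions: 2,4,6-Cl3C6H2COCl, Et3N, toluene, rt; then DMAP, 70 °C
Reagents that add atoms: none
Why: Yamaguchi esterification through the mixed trichlorobenzoic angelic anhydride should acylate the hindered C7 hydroxyl without Z to E isomerisation of the angelate.

Compound list
1 | 2,5,5-trimethylcyclohexane-1,3-dione | CC1C(=O)CC(C)(C)CC1=O | starting material
2 | pent-1-en-3-one (ethyl vinyl ketone) | CCC(=O)C=C | starting material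
3 | 2,5,5-trimethyl-2-(3-oxopentyl)cyclohexane-1,3-dione | CCC(=O)CCC1(C)C(=O)CC(C)(C)CC1=O | intermediate
4 | (8aS)-3,3,5,8a-tetramethyl-3,4,8,8a-tetrahydronaphthalene-1,6(2H,7H)-dione (C9 ketone, C2 enone, C3=C4, angular methyl on C10) | C1C(=O)[C@@]2(C)CCC(=O)C(C)=C2CC1(C)C | intermediate
5 | C9 ethylene ketal of 4 | C1C3(OCCO3)[C@@]2(C)CCC(=O)C(C)=C2CC1(C)C | intermediate
6 | C2 ethyl dienol ether of 5 (C2=C3 and C4=C5) | C1C3(OCCO3)[C@@]2(C)CCC(OCC)=C(C)C2=CC1(C)C | intermediate
7 | C5-hydroxy enone ketal (C5-OH cis to the C10 methyl) | C1C3(OCCO3)[C@@]2(C)CCC(=O)C(C)=C2[C@H](O)C1(C)C | intermediate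
8 | C2 tosylhydrazone of 7 | C1C3(OCCO3)[C@@]2(C)CCC(=NNS(=O)(=O)c3ccc(C)cc3)C(C)=C2[C@H](O)C1(C)C | intermediate
9 | allylic diazene (C2–N=NH) from 8 | C1C3(OCCO3)[C@@]2(C)CCC(N=N)C(C)=C2[C@H](O)C1(C)C | intermediate
10 | cis-fused alkene ketal (C2=C3; C4-H and C5-OH cis to the C10 methyl) | C1C3(OCCO3)[C@@]2(C)CCC=C(C)[C@H]2[C@H](O)C1(C)C | intermediate
11 | cis-fused hydroxy ketone (C9 ketone, C2=C3, C5-OH) | C1C(=O)[C@@]2(C)CCC=C(C)[C@H]2[C@H](O)C1(C)C | intermediate
12 | bis(trimethylsilyl) compound (C7=C9 silyl enol ether, C5 silyl ether) | C1=C(O[Si](C)(C)C)[C@@]2(C)CCC=C(C)[C@H]2[C@H](O[Si](C)(C)C)C1(C)C | intermediate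
13 | siloxycyclopropane (C8 bridging C7 and C9, either cyclopropane face) | C13CC3(O[Si](C)(C)C)[C@@]2(C)CCC=C(C)[C@H]2[C@H](O[Si](C)(C)C)C1(C)C | intermediate
14 | β-chloro ketone (C7 chloride of the cycloheptanone, C5-OH) | ClC1CC(=O)[C@@]2(C)CCC=C(C)[C@H]2[C@H](O)C1(C)C | intermediate
15 | hydroxy cycloheptenone (C9 ketone, C7=C8, C5-OH) | C1=CC(=O)[C@@]2(C)CCC=C(C)[C@H]2[C@H](O)C1(C)C | intermediate
16 | C5 mesylate of 15 | C1=CC(=O)[C@@]2(C)CCC=C(C)[C@H]2[C@H](OS(C)(=O)=O)C1(C)C | intermediate
17 | dienone mesylate (C1 ketone conjugated with C2=C3) | C1=CC(=O)[C@@]2(C)CC(=O)C=C(C)[C@H]2[C@H](OS(C)(=O)=O)C1(C)C | intermediate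
18 | tricyclic dienone, longipina-2,7-diene-1,9-dione | C1=CC(=O)[C@@]2(C)[C@@H]3C(=O)C=C(C)[C@H]2[C@@H]3C1(C)C | intermediate
19 | C7 pinacol boronate of 18 | CC1(C)OB(OC1(C)C)[C@@H]2CC(=O)[C@@]3(C)[C@@H]4C(=O)C=C(C)[C@H]3[C@@H]4C2(C)C | intermediate
20 | ketol, 7-hydroxylongipin-2-ene-1,9-dione | O[C@@H]1CC(=O)[C@@]2(C)[C@@H]3C(=O)C=C(C)[C@H]2[C@@H]3C1(C)C | intermediate
21 | diol, 7,9-dihydroxylongipin-2-en-1-one (hydroxyls trans) | O[C@@H]1C[C@@H](O)[C@@]2(C)[C@@H]3C(=O)C=C(C)[C@H]2[C@@H]3C1(C)C | intermediate
22 | 9-acetate of 21 | O[C@@H]1C[C@@H](OC(C)=O)[C@@]2(C)[C@@H]3C(=O)C=C(C)[C@H]2[C@@H]3C1(C)C | intermediate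
23 | angelic acid, (Z)-2-methylbut-2-enoic acid | C/C=C(/C)C(=O)O | starting material
24 | 9-acetoxy-7-angeloyloxylongipin-2-en-1-one | C/C=C(/C)C(=O)O[C@@H]1C[C@@H](OC(C)=O)[C@@]2(C)[C@@H]3C(=O)C=C(C)[C@H]2[C@@H]3C1(C)C | target

Total step count: 18. Longest linear sequence: 18 steps (from 1 to 24).

Steps most likely to fail

Step 14: displacement at the neopentyl secondary C5 may be slow enough that proton transfer to the extended dienolate, followed by 1,6-elimination of methanesulfonate, or O-alkylation competes. The fallback sets out from 17. Condensation of the C1 ketone with N,N-dimethylhydrazine (AcOH cat.) would give the C1 N,N-dimethylhydrazone F1. LiN(iPr)2 (THF, −78 °C → rt) would form the more nucleophilic aza-enolate at C11 and close the cyclobutane to the tricyclic hydrazone F2. Two-phase aqueous oxalic acid would hydrolyse this and rejoin the route at 18.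

Step 15: addition next to quaternary C6 may be sluggish, or facial selectivity at C7 poor, because the two faces of the cycloheptenone differ only through the remote enone bridge. The fallback sets out from 18. Lanthanum–BINOL-catalysed nucleophilic epoxidation (La(OiPr)3, the BINOL enantiomer that sets the required C7 configuration, Ph3AsO, t-BuOOH, THF) would give the C7–C8 epoxy ketone F3 with oxygen on the C4-side face. SmI2 (THF–MeOH, −78 °C) would cleave the C8–O bond and rejoin the route at 20.

Step 17: site selectivity between the two hindered hydroxyls may be poor, with bis-acetylation or acyl migration. The fallback sets out from 20, where C7 carries the only hydroxyl. Yamaguchi esterification with 23 would give the keto angelate F4. NaBH4 (MeOH–CH2Cl2, −78 °C) would reduce the saturated C9 ketone in preference to the bridged enone to the C9 alcohol F5, with separation of C9 epimers. Ac2O/DMAP would then give 24 directly.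

Further compounds
F1 | step 14 | C1 N,N-dimethylhydrazone of 17 | C1=CC(=O)[C@@]2(C)CC(=NN(C)C)C=C(C)[C@H]2[C@H](OS(C)(=O)=O)C1(C)C
F2 | step 14 | tricyclic C1 N,N-dimethylhydrazone (hydrazone of 18) | C1=CC(=O)[C@@]2(C)[C@@H]3C(=NN(C)C)C=C(C)[C@H]2[C@@H]3C1(C)C
F3 | step 15 | C7–C8 epoxy ketone of 18 (oxygen on the C4 side) | O2[C@@H]1[C@H]2C(=O)[C@@]2(C)[C@@H]3C(=O)C=C(C)[C@H]2[C@@H]3C1(C)C
F4 | step 17 | 7-angelate of ketol 20 | C/C=C(/C)C(=O)O[C@@H]1CC(=O)[C@@]2(C)[C@@H]3C(=O)C=C(C)[C@H]2[C@@H]3C1(C)C
F5 | step 17 | 7-angelate 9-alcohol | C/C=C(/C)C(=O)O[C@@H]1C[C@@H](O)[C@@]2(C)[C@@H]3C(=O)C=C(C)[C@H]2[C@@H]3C1(C)C
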